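Labels: ring A is the benzoate (C1 CO2Me, C2 CH3, C3 H, C4 OH, C5 CH2OH, C6 ether carbon). Ring B is the phthalide arene (C1' ether carbon, C2' CH3, C3' lactone CH2, C4' lactone C=O, C5' OH, C6' OH). Ring C is the lactone fused to ring B at C3'–C4'.
Enabling feature: in ring B the C6' hydroxyl sits beside the ether carbon C1', and ring C spans C3'–C4'. So C3'–C2'–C1'–C6' plus the C6' oxygen is a latent 2,3,4-trisubstituted furan, and C4'–C5' plus the lactone carbonyl is a latent propiolate hanging from the C3' CH2O group.
Cuts, in retrosynthetic order: the ring A ketal; C5'–O (by way of C5'–CHO); C3'–C4' and C5'–C6' together; the tether ester C–O; the C3'–CH2 bond; the O–C1' ether bond; the ring A C5–CH2 bond.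
Forward order: ring A comes from methyl orsellinate. Its C6 oxygen is joined to a bromobutenolide, which is reduced to the furan and given its CH2OH arm. Rings B and C then arise together in one cycloaddition–aromatisation, and C5' is oxygenated last.
Stereochemistry: the target has no stereocentre, and the bridgehead centres of the transient cycloadduct disappear on aromatisation.

Key step: step 11

Remark: the stereocentres of the transient intermediates (chloro ether, lactol, oxa-bridged adduct) form as racemates and are lost again, so no SMILES carries a stereodescriptor.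

Step 1
Reactants: 1 methyl orsellinate (methyl 2,4-dihydroxy-6-methylbenzoate)
Product: 3 methyl 3-formyl-2,4-dihydroxy-6-methylbenzoate, via chloro(methoxy)methyl arene 2 (not isolated)
Conditions: Cl2CHOMe, TiCl4, CH2Cl2, −10 to 0 °C; then 1 M HCl
Reagents that add atoms: dichloromethyl methyl ether COC(Cl)Cl; water O
Why: Rieche formylation: TiCl4 held by the two phenolic oxygens should steer the electrophile to the carbon between them (future C5 of ring A), which both hydroxyls activate, and aqueous acid then hydrolyses chloro ether 2 to the aldehyde.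

Step 2
Reactants: 3 methyl 3-formyl-2,4-dihydroxy-6-methylbenzoate
Product: 4 methyl 2,4-dihydroxy-3-(hydroxymethyl)-6-methylbenzoate
Conditions: NaBH4, THF/MeOH, 0 °C; aq. NH4Cl
Reagents that add atoms: none
Why: Borohydride reduction of an aldehyde, which does not touch the benzoate; the low temperature and the near-neutral quench should hold back loss of water to an ortho-quinone methide.

Step 3
Reactants: 4 methyl 2,4-dihydroxy-3-(hydroxymethyl)-6-methylbenzoate
Product: 5 methyl 5-hydroxy-2,2,7-trimethyl-4H-1,3-benzodioxine-6-carboxylate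
Conditions: Me2C(OMe)2, PPTS (cat.), acetone, rt
Reagents that add atoms: 2,2-dimethoxypropane COC(C)(C)OC
Why: Acid-catalysed transketalisation under equilibrium control: the six-membered ketal should close onto the C4 oxygen because the C6 hydroxyl stays locked in its hydrogen bond to the ester carbonyl, so that exactly the hydroxyl needed for the ether remains free.

Step 4
Reactants: 6 3-methyltetronic acid (4-hydroxy-3-methylfuran-2(5H)-one)
Product: 7 4-bromo-3-methylfuran-2(5H)-one
Conditions: (COBr)2, DMF, CH2Cl2, 0 °C to rt
Reagents that add atoms: oxalyl bromide O=C(Br)C(=O)Br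
Why: Deoxybromination of a vinylogous acid with the bromoiminium salt formed from (COBr)2 and DMF, a standard conversion of tetronic acids; the bromide is chosen over a sulfonate because a phenoxide can attack a sulfonate at sulfur.

Step 5
Reactants: 5 methyl 5-hydroxy-2,2,7-trimethyl-4H-1,3-benzodioxine-6-carboxylate; 7 4-bromo-3-methylfuran-2(5H)-one
Product: 8 methyl 2,2,7-trimethyl-5-[(4-methyl-5-oxo-2,5-dihydrofuran-3-yl)oxy]-4H-1,3-benzodioxine-6-carboxylate
Conditions: Cs2CO3, DMF, 50 °C
Reagents that add atoms: none
Why: Conjugate addition–elimination (vinylogous acyl substitution): the caesium phenoxide adds to the beta carbon of the bromobutenolide and bromide leaves, so the crowded ether oxygen is attached at an open sp2 carbon of a small ring long before ring B exists.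

Step 6
Reactants: 8 aryloxybutenolide
Product: 10 methyl 2,2,7-trimethyl-5-[(4-methylfuran-3-yl)oxy]-4H-1,3-benzodioxine-6-carboxylate, via lactol 9 (not isolated)
Conditions: iBu2AlH (1.1 equiv), CH2Cl2, −78 °C; aq. potassium sodium tartrate; then PPTS (cat.), CH2Cl2, rt
Reagents that add atoms: none
Why: Half-reduction of a butenolide to its lactol followed by acid-catalysed dehydration is a standard furan synthesis; the Lewis-basic vinylogous carbonate should bind and take up hydride at −78 °C well before the ring A ester, which is shielded by two ortho substituents.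

Step 7
Reactants: 10 3-aryloxy-4-methylfuran
Product: 11 methyl 5-[(2-bromo-4-methylfuran-3-yl)oxy]-2,2,7-trimethyl-4H-1,3-benzodioxine-6-carboxylate
Conditions: NBS (1.0 equiv), THF, −78 to 0 °C, dark
Reagents that add atoms: N-bromosuccinimide O=C1CCC(=O)N1Br
Why: Electrophilic aromatic bromination: the aryloxy oxygen makes the neighbouring alpha carbon (future C6') by far the most nucleophilic site of the furan, so one equivalent of NBS should block just that position and leave the alpha carbon next to the methyl group open.

Step 8
Reactants: 11 2-bromo-3-aryloxy-4-methylfuran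
Product: 13 methyl 5-[(2-bromo-5-formyl-4-methylfuran-3-yl)oxy]-2,2,7-trimethyl-4H-1,3-benzodioxine-6-carboxylate, via iminium chloride 12 (not isolated)
Conditions: POCl3, DMF, CH2Cl2, 0 °C to rt; then aq. NaOAc
Reagents that add atoms: N,N-dimethylformamide CN(C)C=O; water O
Why: Vilsmeier–Haack formylation, which can only strike the one free furan carbon (future C3'), a position still far more reactive than the lone C3–H of ring A; it needs no organometallic base and therefore spares the methyl ester.

Step 9
Reactants: 13 bromofuran aldehyde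
Product: 15 methyl 5-{[5-(hydroxymethyl)-4-methylfuran-3-yl]oxy}-2,2,7-trimethyl-4H-1,3-benzodioxine-6-carboxylate, via bromofurfuryl alcohol 14 (not isolated)
Conditions: NaBH4, TMEDA, PdCl2(dppf) (5 mol %), THF, rt
Reagents that add atoms: none
Why: Borohydride reduces the aldehyde at once and, through zerovalent palladium formed from PdCl2(dppf), the same hydride source carries out catalytic hydrodebromination (oxidative addition, hydride transfer, reductive elimination), a known room-temperature dehalogenation of halogenated five-membered heteroarenes that spares esters and ketals.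

Step 10
Reactants: 15 4-aryloxy-3-methylfurfuryl alcohol; 16 propiolic acid
Product: 17 methyl 2,2,7-trimethyl-5-({4-methyl-5-[(prop-2-ynoyloxy)methyl]furan-3-yl}oxy)-4H-1,3-benzodioxine-6-carboxylate
Conditions: DCC, DMAP (5 mol %), CH2Cl2, −20 to 0 °C
Reagents that add atoms: none
Why: Steglich esterification at low temperature, the usual way to acylate acid-sensitive furfuryl alcohols with propiolic acid while keeping conjugate addition of DMAP to the alkyne in check.

Step 11
Reactants: 17 4-aryloxy-3-methylfurfuryl propiolate
Product: 19 methyl 5-[(6-hydroxy-4-methyl-1-oxo-1,3-dihydro-2-benzofuran-5-yl)oxy]-2,2,7-trimethyl-4H-1,3-benzodioxine-6-carboxylate, via oxa-bridged cycloadduct 18 (not isolated)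
Conditions: dry DMSO (0.01 M), BHT (10 mol %), 120 °C, argon; then PPTS (10 mol %), 60 °C
Reagents that add atoms: none
Why: The furan acts as diene through its two alpha carbons and the tethered propiolate as dienophile in a thermal intramolecular [4+2] cycloaddition that forms C3'–C4' (tether-bearing furan carbon to internal alkyne carbon) and C5'–C6' (terminal alkyne carbon to the free alpha carbon) and gives the oxa-bridged diene 18; the C3'–O bond then ionises and loss of the C6' proton delivers phenol 19. The closest known reaction type is the intramolecular Diels–Alder reaction of furans with tethered alkynes followed by aromatisation to phenols. Ring C closes as a five-membered lactone at the moment the C3'–C4' bond forms, the three-atom CH2–O–C(=O) tether allowing only this fused orientation, and ring B closes as the six-membered ring of the same cycloaddition and becomes aromatic when the oxygen bridge opens. No stereocentre is created in 19, since the two bridgehead centres of racemic 18 are erased. The selectivity needed is the direction of bridge opening, and it is secured because only cleavage at the quaternary C3' gives a cation that is tertiary, allylic and carried on to C1', where the aryloxy oxygen stabilises it, while C6' keeps the oxygen and holds the one proton whose loss aromatises the ring. The weak point, the preference of the ester for its extended unreactive rotamer, is countered by the polar solvent, which favours the more polar folded rotamer, by the aryloxy and methyl donors that raise the furan HOMO, by high dilution with BHT against intermolecular reactions, and by the irreversible aromatisation that PPTS completes.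

Step 12
Reactants: 19 6-hydroxyphthalide diaryl ether
Product: 21 methyl 5-[(7-formyl-6-hydroxy-4-methyl-1-oxo-1,3-dihydro-2-benzofuran-5-yl)oxy]-2,2,7-trimethyl-4H-1,3-benzodioxine-6-carboxylate, via hydroxymethyl phenol 20 (not isolated)
Conditions: MgCl2, Et3N, (CH2O)n, MeCN, reflux; aq. citric acid
Reagents that add atoms: paraformaldehyde (as formaldehyde) C=O
Why: Casnati–Skattebøl ortho-formylation: the magnesium phenoxide delivers formaldehyde through a six-membered chelate to the only free ortho carbon C5', and a second formaldehyde oxidises the benzylic alkoxide of 20 by hydride transfer; this carbon-first detour is preferred to direct ortho-oxidation with iodine-based oxidants, which in 2-alkoxyphenols tend to attack the oxygen-bearing ortho carbon and would here cut the diaryl ether.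

Step 13
Reactants: 21 7-formyl-6-hydroxyphthalide diaryl ether
Product: 23 methyl 5-[(6,7-dihydroxy-4-methyl-1-oxo-1,3-dihydro-2-benzofuran-5-yl)oxy]-2,2,7-trimethyl-4H-1,3-benzodioxine-6-carboxylate, via aryl formate 22 (not isolated)
Conditions: 30% aq. H2O2, Na2CO3, THF/H2O, 0 °C to rt, argon; then aq. KHSO4
Reagents that add atoms: hydrogen peroxide OO
Why: Dakin oxidation: hydroperoxide adds to the aldehyde, the aryl group bearing the ortho phenoxide migrates to oxygen and formate 22 is hydrolysed in the same flask, while the hindered ring A ester is inert and a lactone opened by base would reclose on acidification.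

Step 14
Reactants: 23 catechol acetonide
Product: 24 methyl 2-[(6,7-dihydroxy-4-methyl-1-oxo-1,3-dihydro-2-benzofuran-5-yl)oxy]-4-hydroxy-3-(hydroxymethyl)-6-methylbenzoate (CNP0220419.0)
Conditions: 1 M HCl, THF, rt
Reagents that add atoms: none
Why: Acid hydrolysis of the phenol–benzyl alcohol ketal; water as the only nucleophile avoids ether formation at the benzylic carbon, and lactone, methyl ester and diaryl ether are stable to dilute acid at room temperature.

Compound list
1 | methyl orsellinate (methyl 2,4-dihydroxy-6-methylbenzoate) | COC(=O)c1c(C)cc(O)cc1O | starting material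
2 | methyl 3-[chloro(methoxy)methyl]-2,4-dihydroxy-6-methylbenzoate (racemic, not isolated) | COC(=O)c1c(C)cc(O)c(C(Cl)OC)c1O | intermediate
3 | methyl 3-formyl-2,4-dihydroxy-6-methylbenzoate | COC(=O)c1c(C)cc(O)c(C=O)c1O | intermediate
4 | methyl 2,4-dihydroxy-3-(hydroxymethyl)-6-methylbenzoate | COC(=O)c1c(C)cc(O)c(CO)c1O | intermediate
5 | methyl 5-hydroxy-2,2,7-trimethyl-4H-1,3-benzodioxine-6-carboxylate (ring A phenol, acetonide) | COC(=O)c1c(C)cc2OC(C)(C)OCc2c1O | intermediate
6 | 3-methyltetronic acid | CC1=C(O)COC1=O | starting material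
7 | 4-bromo-3-methylfuran-2(5H)-one | CC1=C(Br)COC1=O | intermediate
8 | methyl 2,2,7-trimethyl-5-[(4-methyl-5-oxo-2,5-dihydrofuran-3-yl)oxy]-4H-1,3-benzodioxine-6-carboxylate | COC(=O)c1c(C)cc2OC(C)(C)OCc2c1OC1=C(C)C(=O)OC1 | intermediate
9 | methyl 5-[(5-hydroxy-4-methyl-2,5-dihydrofuran-3-yl)oxy]-2,2,7-trimethyl-4H-1,3-benzodioxine-6-carboxylate (lactol, racemic, not isolated) | COC(=O)c1c(C)cc2OC(C)(C)OCc2c1OC1=C(C)C(O)OC1 | intermediate
10 | methyl 2,2,7-trimethyl-5-[(4-methylfuran-3-yl)oxy]-4H-1,3-benzodioxine-6-carboxylate | COC(=O)c1c(C)cc2OC(C)(C)OCc2c1Oc1cocc1C | intermediate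
11 | methyl 5-[(2-bromo-4-methylfuran-3-yl)oxy]-2,2,7-trimethyl-4H-1,3-benzodioxine-6-carboxylate | COC(=O)c1c(C)cc2OC(C)(C)OCc2c1Oc1c(Br)occ1C | intermediate
12 | N-{[5-bromo-4-(aryloxy)-3-methylfuran-2-yl]methylidene}-N-methylmethanaminium chloride, aryl = ring A acetonide (not isolated) | COC(=O)c1c(C)cc2OC(C)(C)OCc2c1Oc1c(Br)oc(C=[N+](C)C)c1C.[Cl-] | intermediate
13 | methyl 5-[(2-bromo-5-formyl-4-methylfuran-3-yl)oxy]-2,2,7-trimethyl-4H-1,3-benzodioxine-6-carboxylate | COC(=O)c1c(C)cc2OC(C)(C)OCc2c1Oc1c(Br)oc(C=O)c1C | intermediate
14 | methyl 5-{[2-bromo-5-(hydroxymethyl)-4-methylfuran-3-yl]oxy}-2,2,7-trimethyl-4H-1,3-benzodioxine-6-carboxylate (not isolated) | COC(=O)c1c(C)cc2OC(C)(C)OCc2c1Oc1c(Br)oc(CO)c1C | intermediate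
15 | methyl 5-{[5-(hydroxymethyl)-4-methylfuran-3-yl]oxy}-2,2,7-trimethyl-4H-1,3-benzodioxine-6-carboxylate | COC(=O)c1c(C)cc2OC(C)(C)OCc2c1Oc1coc(CO)c1C | intermediate
16 | propiolic acid | C#CC(=O)O | starting material
17 | methyl 2,2,7-trimethyl-5-({4-methyl-5-[(prop-2-ynoyloxy)methyl]furan-3-yl}oxy)-4H-1,3-benzodioxine-6-carboxylate (key-step precursor) | C#CC(=O)OCc1occ(Oc2c(C(=O)OC)c(C)cc3OC(C)(C)OCc23)c1C | intermediate
18 | lactone-fused 7-oxabicyclo[2.2.1]hepta-2,5-diene: oxygen bridge C3'–O–C6', C1'(aryloxy)=C2'(CH3), C4'=C5'H, lactone across C3'–C4' (racemic, not isolated) | O=C1OCC23OC(C=C12)C(Oc1c(C(=O)OC)c(C)cc4OC(C)(C)OCc14)=C3C | intermediate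
19 | methyl 5-[(6-hydroxy-4-methyl-1-oxo-1,3-dihydro-2-benzofuran-5-yl)oxy]-2,2,7-trimethyl-4H-1,3-benzodioxine-6-carboxylate (key-step product) | COC(=O)c1c(C)cc2OC(C)(C)OCc2c1Oc1c(C)c2COC(=O)c2cc1O | intermediate
20 | methyl 5-{[6-hydroxy-7-(hydroxymethyl)-4-methyl-1-oxo-1,3-dihydro-2-benzofuran-5-yl]oxy}-2,2,7-trimethyl-4H-1,3-benzodioxine-6-carboxylate (as magnesium salt, not isolated) | COC(=O)c1c(C)cc2OC(C)(C)OCc2c1Oc1c(C)c2COC(=O)c2c(CO)c1O | intermediate
21 | methyl 5-[(7-formyl-6-hydroxy-4-methyl-1-oxo-1,3-dihydro-2-benzofuran-5-yl)oxy]-2,2,7-trimethyl-4H-1,3-benzodioxine-6-carboxylate | COC(=O)c1c(C)cc2OC(C)(C)OCc2c1Oc1c(C)c2COC(=O)c2c(C=O)c1O | intermediate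
22 | methyl 5-{[7-(formyloxy)-6-hydroxy-4-methyl-1-oxo-1,3-dihydro-2-benzofuran-5-yl]oxy}-2,2,7-trimethyl-4H-1,3-benzodioxine-6-carboxylate (not isolated) | COC(=O)c1c(C)cc2OC(C)(C)OCc2c1Oc1c(C)c2COC(=O)c2c(OC=O)c1O | intermediate
23 | methyl 5-[(6,7-dihydroxy-4-methyl-1-oxo-1,3-dihydro-2-benzofuran-5-yl)oxy]-2,2,7-trimethyl-4H-1,3-benzodioxine-6-carboxylate | COC(=O)c1c(C)cc2OC(C)(C)OCc2c1Oc1c(C)c2COC(=O)c2c(O)c1O | intermediate
24 | methyl 2-[(6,7-dihydroxy-4-methyl-1-oxo-1,3-dihydro-2-benzofuran-5-yl)oxy]-4-hydroxy-3-(hydroxymethyl)-6-methylbenzoate (CNP0220419.0) | COC(=O)c1c(C)cc(O)c(CO)c1Oc1c(C)c2c(c(O)c1O)C(=O)OC2 | target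

Total step count: 14.
Longest linear sequence: 13 steps (steps 1–3 and 5–14). Step 4 is a one-step side branch.

The three steps most likely to fail:

Step 11. The ester may stay in its extended rotamer. Ring closure would then be outrun by ionisation of the electron-rich furfuryl ester or by oligomerisation of the alkyne.
- The fallback sets out from 15 and comes back at 19. It runs the cycloaddition bimolecularly and closes ring C afterwards.
- Alcohol 15 is heated with an excess of methyl propiolate in toluene at 90 °C.
- The aryloxy enol ether makes the free alpha carbon the nucleophilic end of the diene. That carbon should therefore bond to the terminal alkyne carbon and give the oxa-bridged adduct F1.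
- PPTS in warm toluene opens the bridge, in the same direction as in the main route, to the hydroxy ester F2.
- The CH2OH group of F2 lies ortho to the new ester and should lactonise under the same conditions to 19.

Step 5. Conjugate addition of the hindered, hydrogen-bonded phenoxide may be too slow, while the base consumes the bromobutenolide through gamma-deprotonation.
- The fallback sets out from 5 and comes back at 10. It makes the ether by substitution at an sp3 carbon and builds the five-membered ring afterwards.
- Hydroxyacetone and bromoacetyl bromide (pyridine, CH2Cl2, 0 °C) give 2-oxopropyl bromoacetate F3.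
- F3 alkylates phenol 5 (K2CO3, acetone, reflux) to the aryloxyacetate F4.
- DBU in MeCN brings about an intramolecular aldol condensation onto the ketone and gives the isomeric butenolide F5.
- Reduction with iBu2AlH at −78 °C gives its lactol F6, and PPTS dehydrates this to the same furan 10.

Step 12. Carbon–carbon bond formation at C5' may fail because the neighbouring lactone carbonyl deactivates this carbon, so that the phenoxide only forms formaldehyde acetals on oxygen.
- The fallback sets out from 19 and comes back at 23. It replaces the formylation–Dakin pair by a one-electron oxidation.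
- (KSO3)2NO in acetone/aq. KH2PO4 (Teuber oxidation) converts the phenol to the ortho-quinone F7. The para carbon C3' is blocked and C5' is the only ortho carbon that bears hydrogen.
- Aqueous Na2S2O4 then reduces F7 to catechol 23.

Further compounds
F1 | step 11 | methyl 5-{[4-(hydroxymethyl)-5-(methoxycarbonyl)-3-methyl-7-oxabicyclo[2.2.1]hepta-2,5-dien-2-yl]oxy}-2,2,7-trimethyl-4H-1,3-benzodioxine-6-carboxylate (racemic) | COC(=O)C1=CC2OC1(CO)C(C)=C2Oc1c(C(=O)OC)c(C)cc3OC(C)(C)OCc13
F2 | step 11 | methyl 5-[6-hydroxy-3-(hydroxymethyl)-4-(methoxycarbonyl)-2-methylphenoxy]-2,2,7-trimethyl-4H-1,3-benzodioxine-6-carboxylate | COC(=O)c1cc(O)c(Oc2c(C(=O)OC)c(C)cc3OC(C)(C)OCc23)c(C)c1CO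
F3 | step 5 | 2-oxopropyl bromoacetate | CC(=O)COC(=O)CBr
F4 | step 5 | methyl 2,2,7-trimethyl-5-[2-oxo-2-(2-oxopropoxy)ethoxy]-4H-1,3-benzodioxine-6-carboxylate | CC(=O)COC(=O)COc1c(C(=O)OC)c(C)cc2OC(C)(C)OCc12
F5 | step 5 | methyl 2,2,7-trimethyl-5-[(4-methyl-2-oxo-2,5-dihydrofuran-3-yl)oxy]-4H-1,3-benzodioxine-6-carboxylate | CC1=C(Oc2c(C(=O)OC)c(C)cc3OC(C)(C)OCc23)C(=O)OC1
F6 | step 5 | methyl 5-[(2-hydroxy-4-methyl-2,5-dihydrofuran-3-yl)oxy]-2,2,7-trimethyl-4H-1,3-benzodioxine-6-carboxylate (lactol, racemic) | CC1=C(Oc2c(C(=O)OC)c(C)cc3OC(C)(C)OCc23)C(O)OC1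
F7 | step 12 | methyl 2,2,7-trimethyl-5-[(4-methyl-1,6,7-trioxo-1,3,6,7-tetrahydro-2-benzofuran-5-yl)oxy]-4H-1,3-benzodioxine-6-carboxylate | O=C1C(=O)C(Oc3c(C(=O)OC)c(C)cc4OC(C)(C)OCc34)=C(C)C2=C1C(=O)OC2
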